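A one-step world draws a flat line: two products from one branch keep one ratio throughout. The north flask does not, so we follow its capture odds O, c(other capture product) over c(target), on a logarithmic scale; the share asked is O over one plus O.

| flask | substrate | first nucleophile | second nucleophile | remark | time |
|---|---|---|---|---|---|
| north | 37 mM | 37 mM | 37 mM | the very flask that is asked about, followed so far |  |
| south-west | 37 mM | 37 mM | 56 mM | run made earlier |  |
| flask | 37 mM | 37.0 mM | 37.0 mM |  | 25 h |

- north (time / min: other capture product / %, target / %): 30.0: 10.1, 9.6; 60.0: 14.7, 12.5; 90.0: 17.4, 12.2; 120: 18.4, 11.5
- south-west (time / h: other capture product / %, target / %): 3.00: 27.0, 8.7; 8.00: 27.3, 7.4; 15.0: 27.8, 6.8; 25.0: 28.1, 7.2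

(each reading ± 0.5 percentage points)

1. share of other capture product in other capture product plus target at 3.0 min
2. share of other capture product in other capture product plus target at 1.0 h
3. share of other capture product in other capture product plus target at 25 h
4. which of other capture product and target there is more of at 25 h



1. Slope. North odds read 1.05 at 30.0 min and 1.60 at 120 min. In powers of ten, that is a rise of 0.121 /h.

2. Start. Carried back to 3.0 min, this line gives odds of 0.928, a share of 48.1%. It is a chord through a bending curve, so we hold it as a high mark.

3. Crossing. At the first north reading the two products differ by 0.5 percentage points against a scatter of 0.5 points, so we place the crossing O = one near that reading. At 1.0 h the north reading gives a share of 54.0%.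

4. Level. The south-west run stays flat within scatter from 8.00 h, and its pooled late readings give odds of 3.89. It differs from north in its second nucleophile charge, so we take end odds as proportional to c(second nucleophile), with first nucleophile held at 37 mM. Dividing gives 0.0694 /mM: the end odds per millimolar of second nucleophile.

5. Knee. For the north flask, we reckon a level of 2.57, a share of 72.0%. The line from step 1 reaches it near 3.69 h, earlier than 25 h, so we expect north on its level then, with other capture product ahead.

6. Forecast. The forecast gives 48%, 54%, 75% and other capture product ahead, holding that “target is the kinetic product and leaks away or re-equilibrates”. Our level share of 72.0% lies lower than its 75%.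

7. Result. The north flask gives 42.9%, 53.1% and 71.2%, with other capture product ahead. Its 20.0% against 8.08% makes end odds of 2.48, beside our 2.57. The share at 3.0 min lies below both the forecast and our mark.

    substrate → intermediate (k = 1.30 /h)
    substrate + intermediate → side product (k = 17.0 /M/h)
    first nucleophile ⇌ dormant form (K = 2.60, k = 0.290 /h)
    target ⇌ isomer of the product (K = 1.70, k = 0.560 /h)
    intermediate → solvolysis product (k = 240 /h)
    second nucleophile + intermediate → other capture product (k = 2500 /M/h)
    first nucleophile + intermediate → target (k = 3400 /M/h)

8. Neighbour. A flask charged with 150 mM of second nucleophile, all else as in north, gets end odds of 10.4 from the same factor, a share of 91.2%. That flask gives 90.8%, with target at 5.15%.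

The runs come from a simulation with constants of no real substance, noise included.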